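Ask what the south-east flask holds at its last reading and which remedy lifts G most. Find the end state first, then how fast it comes.

| setting | south-east | south | flask |
|---|---|---|---|
| J | 0.015 M | 0.015 M | 0.015 M |
| temperature | 25 °C | 20 °C | 25 °C |
| remark | the very flask that is asked about, followed so far | run made earlier |  |
| time |  |  | 30 h |

| south-east: time / h | south-east: G / % | south: time / h | south: G / % |
|---|---|---|---|
| 5.00 | 42 | 5.00 | 33 |
| 10.0 | 60 | 10.0 | 51 |
| 15.0 | 60 | 15.0 | 53 |
| 20.0 | 63 | 20.0 | 55 |
| 25.0 | 64 | 25.0 | 55 |
| 30.0 | 65 | 30.0 | 54 |

(each reading ± 1.5 percentage points)

- Sunday's: change nothing and wait 10 h more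
- Tuesday's: at 30 h raise the temperature by 25 K, then wait 10 h
- Saturday's: at 30 h take out 90% of the G then present, then wait 10 h

- a species is counted by the J in it: one G counts as two
- given per volume of solution although it is solid: J
- G that was removed still counts
- at the start none of J is in solution

1. G, in percent of the J first charged, at 30 h
2. the remedy with the largest gain of G, or "none" below 2 percentage points (Sunday's / Tuesday's / Saturday's / none)
3. G present, with what was taken out counted in, in percent of the J first charged, after Sunday's
4. G present, with what was taken out counted in, in percent of the J first charged, after Saturday's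

Read the end state off the south-east flask. Call its last reading, 65.0%, the end share: the part of what has reacted that stands as G once the climb stops. Take that reading as "now", give or take 1.5 percentage points.

Climb the ladder in the south-east flask, fastest rung first, assuming that what is not G can return to G in the same share. My own reckoning for Saturday's:

taken out = 58.5%

pool left = 41.5%

G regained in the pool = end share × pool = 27.0%

total = 85.5%

At the early pace, 42% of G in 5.00 h, the refill takes 2.44 h, shorter than the 10 h allowed. So expect Saturday's to reach its end within the wait.

Next rung: at that pace the first fill comes to 7.74 h, well inside 30 h.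

Slowest rung: the creep. The last 10.0 h added 2 points, which two readings with this scatter can show by chance. Put Sunday's at the reading itself, inside the 2 points margin.

The south flask differs from the south-east flask in temperature, and its last reading stands lower, so read heat as moving the end. Compare the odds of these last readings:

south-east 1.86, south 1.17

Assume the same factor at each step and repeat it 5 times for the 25 K rise:

end share when hot = 94.8%

So pick Tuesday's, above Saturday's.

The forecast gives 64% for now, 65% after Sunday's and 88% after Saturday's, with Tuesday's as best. For Saturday's it argues “Removing G therefore restarts the reaction”. Its Saturday figure stands above my 85.5%, and its now stands below my 65.0%.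

The flask gives 63.8%, then 64.3% after Sunday's and 84.2% after Saturday's. Tuesday's gains most, 27 points against 20 points for Saturday's and 0.41 points for Sunday's.

    2 D → G (k = 0.0150 L mol⁻¹ s⁻¹, Ea = 69.0 kJ mol⁻¹)
    G ⇌ L (K = 0.530, k = 1.20 × 10⁻⁴ s⁻¹, Ea = 92.0 kJ mol⁻¹, ΔH = −56.0 kJ mol⁻¹)
    J ⇌ D, rate k3*(cs3 - [D]) while solid is left; crystals form when [D] > cs3 (solubility = 8.60 mM, k = 1.50 × 10⁻⁴ s⁻¹)
    (constants at 25 °C)

The end share reads the split of G against L, a case of thermodynamic control. Strike out the loss of G to L and the asked flask holds 97.6% instead of 63.8%, so this loss caps G. In the asked flask as it stands at 30.0 h, 65.0% of what is not D, the 2.36% left aside, gives 63.5%. In the neighbour stopped at 8.0 h, 15% is still J or D, so 65.0% of the remainder gives 55.2%, and that flask holds 57.3% of G.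

The data are simulated for an exercise, and the scatter is random.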